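## The problem

The target **31** is an eleven-membered carbocycle, numbered here C1 (quaternary; methyl and the side chain C1'–C5'), C2=C3 (E), C4 (carbinol carbon carrying the 3-methylbut-2-enoate), C5–C6 (oxirane, methyl on C5), C7, C8, C9 (bearing the hydroxymethyl carbon C12), C10 and C11; the same numbers are used for all open-chain precursors. A ring of this size has to be closed against strain and entropy, and the closing bond must leave C9=C10 with C8 and C11 cis and C2=C3 trans. There are five stereocentres: the all-carbon quaternary C1 (S), the contiguous triad C4 (R), C5 (R), C6 (S) with a trans trisubstituted oxirane, and the side-chain carbinol C3' (R). Within the triad the oxirane can steer C4 through its oxygen, but C1 and C3' are insulated from the triad and from each other, so three independent sources of absolute configuration are needed. The oxirane lies next to an allylic ester and tolerates neither acid (opening with acyloxy participation) nor hard nucleophiles; the senecioate excludes hydride donors stronger than borohydride and strong base; two allylic alcohols and a 1,1-disubstituted olefin call for near-neutral late steps. The enabling feature is that the C5–C6 oxirane adjoins oxygenated C4: at the ketone level C5 is the α-carbon of an enone and its only enolisable position (C3 is vinylic, C1 has no hydrogen), so the methyl-bearing oxirane is the Darzens product of an α-chloro ethyl ketone and a C6 aldehyde. The same C4 ketone then lets the finished oxirane set C4.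

## Retrosynthesis

**C9=C10 (ring closure).** Target **31** is taken back to its triisopropylsilyl ether **30** and, by raising C12 to the aldehyde level, to enal **29**. The C9=C10 bond of **29** is cut by a retro-aldol condensation to dialdehyde **28**. This cut is preferred to C8–C9 or C10–C11 because both termini then arise from simple primary silyl ethers, and because the thermodynamically favoured (E)-enal has the formyl group trans to C11, which is the ring-cis geometry required. The precursor is acyclic and already holds every stereocentre. The forward step must close the eleven-membered ring from the enamine of the correct aldehyde, and the reduction after it must spare the ester.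

**C4 ester and C4 configuration.** Dialdehyde **28** comes from diol **27** and bis-silyl ether **26** without any C–C cut. The C4–O ester bond of **26** is cut to 3-methylbut-2-enoic acid **25** and the C4-epimeric alcohol **24**. Chelation-controlled reduction of ketone **23** should give the erythro alcohol whereas the target is threo, so a Mitsunobu esterification installs the ester and corrects C4 in one operation. The alternative of esterifying a threo alcohol directly would need a reduction against the chelate preference. The forward steps must reduce the enone 1,2 and substitute at a hindered allylic carbinol with clean inversion.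

**C5–C6 and C5–O (key cut).** The oxirane of **23** is opened to α-chloro enone **18** (fragment 1) and 5-silyloxypentanal **21** (fragment 2). Against epoxidation of a C5=C6 olefin this cut is convergent, joins a C15 and a C5 piece, and makes the oxirane when no other olefin competes for an oxidant. Against cutting C4–C5 it keeps the C4 carbonyl, which is needed both for enolisation and for setting C4 afterwards. Fragment **21** is achiral and **18** carries only the two remote centres. The forward reaction must create C5 and C6 under catalyst control and deliver the trans oxirane.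

**C3–C4 and C5–Cl.** Removing chlorine from **18** gives ethyl enone **16**, whose C3–C4 bond is cut to propanoyl chloride **14** and the E-alkenyl metal from terminal alkyne **13**. An olefination of a C2 aldehyde is the neighbouring option, but the alkyne is what the construction of C1 supplies, and hydrometalation gives the E olefin without isomers. The forward steps need chemoselectivity for the alkyne over the isopropenyl group; the site of enolisation for chlorination is fixed by the substitution pattern.

**Side-chain carbinol C3'.** Alkyne **13** is traced through silyl ether **12** and allylic alcohol **11** to oxirane **10** and the prenyl-type olefin of **9**. No skeletal bond is cut: asymmetric epoxidation and base-induced isomerisation convert the trisubstituted olefin into the isopropenyl carbinol. This is preferred to adding an isopropenyl metal to a C3' aldehyde because the carbons are already present and the configuration comes from a catalyst of predictable sense. The isomerisation must remove a methyl proton only.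

**Quaternary centre C1.** Silyl ether **9** derives from alcohol **8** and enyne **6**. The vinyl terminus of **6** (C10) is removed via aldehyde **5** to diol **4**, and the C1–C2 bond of **4** is cut to ethynyltrimethylsilane **3** and (2R,3R)-epoxygeraniol **2**, made from geraniol **1**. Enolate alkylation at C1 was set aside because it needs an auxiliary and two alkylations; the epoxide opening transfers the dependable enantioselectivity of allylic alcohol epoxidation to a quaternary carbon with inversion. The forward reaction must attack the fully substituted oxirane carbon; the diol left behind is a latent C11 aldehyde.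

**Fragment 2.** Aldehyde **21** is the oxidised mono-silyl ether **20** of pentane-1,5-diol **19**; its carbons become C6–C9 and C12.

## Roads not taken

**Alternative 1:** The eleven-membered ring is traced to a seven-membered one by breaking C1–C11 and re-forming C3–C9, which leads to the cis-1,2-dialkenylcycloheptanol A1. In the forward sense KH and 18-crown-6 would trigger an anionic oxy-Cope rearrangement of A1, and PhNTf2 would trap the C9 enolate as enol triflate A2.
- Merits: the medium ring arises by ring expansion, not by end-to-end closure, so dilution and oligomerisation are not an issue. The concerted transition state sets C1 and both olefin geometries at once, and the triflate is a regiodefined handle for C12.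
- Weak points: A1 needs five correctly related stereocentres on a cycloheptane, the cis relation of the two alkenyl groups and a defined trisubstituted olefin, and a chair or boat pathway would give opposite C1. Forming a quaternary carbon at the diene terminus slows the rearrangement. The oxirane must still be made late from the protected diol, followed by carbonylation, reduction, PMB removal and esterification.
- Comparison: as a ring-forming event this road is better than the chosen plan, and it fixes C1 and C9=C10 together. The chosen plan sets against it convergence, an oxirane that appears in its final form at the fragment union, and a much shorter sequence after the key step.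

**Alternative 2:** The C4–C5 bond is cut to the acyclic iodo enal A3. CrCl2 with catalytic NiCl2 would convert the alkenyl iodide into an alkenylchromium species that adds to the enal carbonyl and closes the ring as bis-allylic alcohol A4.
- Merits: this is the most dependable closure of strained medium carbocycles, it tolerates dense functionality, and both trisubstituted olefins are fixed beforehand.
- Weak points: C4 forms as both epimers in an acid-labile bis-allylic position. The oxirane then has to be placed on C5=C6 in a ring holding four olefins, with a facial sense that depends on ring conformation and on the C4 epimer. The whole triad is therefore left to late substrate control, with oxidation–reduction or resolution needed to converge.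
- Comparison: for ring closure this road is more certain than the aldol condensation used here. The chosen plan answers with catalyst-controlled C5/C6 set when no other olefin is present, and with C4 set by chelation control on an acyclic ketone.

**Alternative 3:** The same C9=C10 bond is cut, but to phosphonate aldehyde A5. Under LiCl and DBU in acetonitrile at high dilution its carbanion would undergo an intramolecular Horner–Wadsworth–Emmons reaction to enoate A6.
- Merits: the olefination is irreversible and mild, has broad macrocyclic use, and an α-substituted phosphonoacetate gives the (E)-enoate, which is the ring-cis geometry.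
- Weak points: the key step builds only the ring, so the triad must be made separately. The acidic phosphonoacetate cannot pass through base-mediated fragment unions and has to be introduced late. The enoate needs i-Bu2AlH, which excludes the senecioate, so C4 must stay protected and be esterified after the reduction.
- Comparison: this closure is more certain than the aldol condensation and gives the same geometry. The chosen plan offers two aldehydes from two simple silyl ethers, an enal that needs only borohydride in the presence of the ester, and a key step that builds the oxirane itself. The phosphonate closure is kept as the fallback for step 20.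

Key step: step 15

Assumption: one of the two pseudoenantiomeric cinchona-ammonium salts is taken to induce the (5R,6S) sense in step 15; which one does so is to be established on the first run.

## Steps

Step 1
Reactants: 1 geraniol
Product: 2 (2R,3R)-2,3-epoxygeraniol
Conditions: Ti(OiPr)4 (cat.), D-(−)-diethyl tartrate (cat.), t-BuOOH, 4 Å MS, CH2Cl2, −20 °C
Reagents that add atoms: tert-butyl hydroperoxide, CC(C)(C)OO
Why: Sharpless asymmetric epoxidation; the titanium–tartrate complex binds the allylic hydroxyl and delivers oxygen to one face of the 2,3-olefin, setting the oxirane as (2R,3R), while the 6,7-olefin has no directing hydroxyl and stays intact.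

Step 2
Reactants: 2 (2R,3R)-2,3-epoxygeraniol; 3 ethynyltrimethylsilane
Product: 4 (2S,3R)-3,7-dimethyl-3-[(trimethylsilyl)ethynyl]oct-6-ene-1,2-diol
Conditions: 3, n-BuLi, toluene, 0 °C; Et2AlCl; then 2, 0 °C → rt
Reagents that add atoms: none
Why: Ring opening of a 2,3-epoxy alcohol by an alkynylalane; the aluminium alkoxide of 2 activates the oxirane and the alkynyl group attacks C3, the carbon best able to bear positive charge, anti to the breaking C–O bond, so the quaternary centre (ring C1) is set with inversion.

Step 3
Reactants: 4 (2S,3R)-alkynyl diol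
Product: 5 (2R)-2,6-dimethyl-2-[(trimethylsilyl)ethynyl]hept-5-enal
Conditions: NaIO4, THF/H2O, 0 °C → rt
Reagents that add atoms: none
Why: Periodate glycol cleavage removes the terminal carbon as formaldehyde; the aldehyde has no α-hydrogen, so the quaternary centre cannot epimerise.

Step 4
Reactants: 5 (2R)-alkynyl aldehyde
Product: 6 [(3S)-3-ethenyl-3,7-dimethyloct-6-en-1-yn-1-yl]trimethylsilane
Conditions: Ph3PCH3Br, KN(SiMe3)2, THF, 0 °C; then 5, −78 °C → rt
Reagents that add atoms: methyltriphenylphosphonium bromide, C[P+](c1ccccc1)(c1ccccc1)c1ccccc1.[Br-]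
Why: Wittig methylenation; the unstabilised ylide reacts readily even with an α-quaternary aldehyde and supplies the carbon that becomes C10.

Step 5
Reactants: 6 (3S)-enyne
Product: 8 (3S)-3,7-dimethyl-3-[(trimethylsilyl)ethynyl]oct-6-en-1-ol, via B-alkyl-9-BBN adduct 7 (not isolated)
Conditions: 9-BBN, THF, 0 °C → rt; then NaBO3·4H2O, H2O, rt
Reagents that add atoms: 9-borabicyclo[3.3.1]nonane (boron only in intermediate 7), B1C2CCCC1CCC2; sodium perborate NaBO3·4H2O (oxygen), [Na+].[Na+].O[B-]1(O)OO[B-](O)(O)OO1
Why: Hydroboration–oxidation; 9-BBN adds to the monosubstituted vinyl group with boron on the terminal carbon and is too bulky for the trisubstituted olefin or the silyl-capped alkyne, and perborate oxidises the C–B bond mildly enough to keep the C–Si bond.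

Step 6
Reactants: 8 (3S)-primary alcohol
Product: 9 tert-butyl({(3S)-3,7-dimethyl-3-[(trimethylsilyl)ethynyl]oct-6-en-1-yl}oxy)dimethylsilane
Conditions: TBSCl, imidazole, DMF, rt
Reagents that add atoms: tert-butyldimethylsilyl chloride, CC(C)(C)[Si](C)(C)Cl
Why: Standard silylation of a primary alcohol; the TBS ether protects the future C10 oxygen through the base-mediated steps up to the fragment union.

Step 7
Reactants: 9 TBS ether
Product: 10 tert-butyl({(3S)-5-[(2R)-3,3-dimethyloxiran-2-yl]-3-methyl-3-[(trimethylsilyl)ethynyl]pentyl}oxy)dimethylsilane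
Conditions: D-fructose-derived Shi ketone (30 mol%), KHSO5 (as Oxone, 2KHSO5·KHSO4·K2SO4), K2CO3, Bu4NHSO4 (cat.), MeCN/CH2(OMe)2/aq. Na2B4O7 buffer, 0 °C
Reagents that add atoms: potassium peroxymonosulfate KHSO5 (oxygen), [K+].[O-]S(=O)(=O)OO
Why: Shi epoxidation; the chiral dioxirane attacks the only olefin, an electron-rich trisubstituted one, through a spiro transition state that sets the oxirane CH carbon (later C3') as R, and the silyl-capped alkyne is inert to dioxiranes.

Step 8
Reactants: 10 (R)-oxirane
Product: 11 (3R,6S)-8-[(tert-butyldimethylsilyl)oxy]-2,6-dimethyl-6-[(trimethylsilyl)ethynyl]oct-1-en-3-ol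
Conditions: lithium 2,2,6,6-tetramethylpiperidide, Et2AlCl, toluene, 0 °C; then 10, 0 °C → rt
Reagents that add atoms: none
Why: Base-induced isomerisation of an epoxide to an allylic alcohol with an aluminium amide; aluminium binds the oxirane oxygen and the hindered amide removes a methyl proton as the C–O bond at the dimethyl-substituted carbon breaks, so the isopropenyl carbinol forms and the C3'–O bond keeps its R configuration.

Step 9
Reactants: 11 (3R,6S)-allylic alcohol
Product: 12 tert-butyl({(3S,6R)-3,7-dimethyl-6-[(triisopropylsilyl)oxy]-3-[(trimethylsilyl)ethynyl]oct-7-en-1-yl}oxy)dimethylsilane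
Conditions: TIPSOTf, 2,6-lutidine, CH2Cl2, −78 °C → 0 °C
Reagents that add atoms: triisopropylsilyl trifluoromethanesulfonate, CC(C)[Si](C(C)C)(C(C)C)OS(=O)(=O)C(F)(F)F
Why: Silylation of a hindered secondary alcohol with a silyl triflate; the TIPS ether is chosen to outlast the later removal of the primary TBS ethers.

Step 10
Reactants: 12 C-silyl alkyne
Product: 13 tert-butyl({(3S,6R)-3-ethynyl-3,7-dimethyl-6-[(triisopropylsilyl)oxy]oct-7-en-1-yl}oxy)dimethylsilane
Conditions: K2CO3 (cat.), MeOH, rt
Reagents that add atoms: none
Why: Base-catalysed methanolysis of the C(sp)–Si bond; the alkyl silyl ethers are stable to carbonate in methanol.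

Step 11
Reactants: 13 terminal alkyne; 14 propanoyl chloride
Product: 16 (4E,6S,9R)-6-{2-[(tert-butyldimethylsilyl)oxy]ethyl}-6,10-dimethyl-9-[(triisopropylsilyl)oxy]undeca-4,10-dien-3-one, via (E)-alkenylzirconocene chloride 15 (not isolated)
Conditions: Cp2Zr(H)Cl, THF, rt; then 14, CuBr·SMe2 (10 mol%), rt
Reagents that add atoms: Cp2Zr(H)Cl (zirconium only in intermediate 15), [H][Zr](Cl)(C1C=CC=C1)C1C=CC=C1
Why: Hydrozirconation followed by copper-catalysed acylation; Cp2Zr(H)Cl adds syn to the terminal alkyne with zirconium on the terminal carbon, and the E-alkenyl group is passed to copper and acylated with retention of geometry. The hindered isopropenyl group reacts with the hydride far more slowly than the alkyne.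

Step 12
Reactants: 16 ethyl enone
Product: 18 (4E,6S,9R)-6-{2-[(tert-butyldimethylsilyl)oxy]ethyl}-2-chloro-6,10-dimethyl-9-[(triisopropylsilyl)oxy]undeca-4,10-dien-3-one (fragment 1; both epimers at the chlorine-bearing carbon C5), via trimethylsilyl dienol ether 17 (not isolated)
Conditions: LiN(iPr)2, Me3SiCl, THF, −78 °C; then NCS, CH2Cl2, 0 °C
Reagents that add atoms: chlorotrimethylsilane (silicon only in intermediate 17), C[Si](C)(C)Cl; N-chlorosuccinimide, O=C1CCC(=O)N1Cl
Why: Kinetic enolisation and electrophilic chlorination; only the ethyl CH2 can be deprotonated (the other side is vinylic and the γ-carbon is quaternary), and NCS chlorinates the silyl dienol ether at that carbon. The C–Cl centre is left uncontrolled because it is erased on enolisation in step 15.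

Step 13
Reactants: 19 pentane-1,5-diol
Product: 20 5-[(tert-butyldimethylsilyl)oxy]pentan-1-ol
Conditions: NaH (1 equiv), THF, 0 °C → rt; then TBSCl
Reagents that add atoms: tert-butyldimethylsilyl chloride, CC(C)(C)[Si](C)(C)Cl
Why: Monosilylation of a symmetrical diol through its sparingly soluble monosodium alkoxide, which biases the reaction toward the mono-ether.

Step 14
Reactants: 20 mono-silyl ether
Product: 21 5-[(tert-butyldimethylsilyl)oxy]pentanal (fragment 2)
Conditions: PhI(OAc)2, TEMPO (cat.), CH2Cl2, rt
Reagents that add atoms: none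
Why: Nitroxyl-catalysed oxidation of a primary alcohol, which stops at the aldehyde and leaves the silyl ether alone.

Step 15
Reactants: 18 α-chloro enone (fragment 1); 21 5-[(tert-butyldimethylsilyl)oxy]pentanal (fragment 2)
Product: 23 (2E,4S,7R)-1-{(2R,3S)-3-[4-(tert-butyldimethylsilyloxy)butyl]-2-methyloxiran-2-yl}-4-{2-[(tert-butyldimethylsilyl)oxy]ethyl}-4,8-dimethyl-7-[(triisopropylsilyl)oxy]nona-2,8-dien-1-one, via chlorohydrin aldolate 22 (not isolated)
Conditions: LiOH·H2O, N-[4-(trifluoromethyl)benzyl]cinchonidinium or N-[4-(trifluoromethyl)benzyl]cinchoninium bromide (10 mol%; the pseudoenantiomer that gives 5R,6S in ring numbering), n-Bu2O, 4 °C; 21 in excess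
Reagents that add atoms: none
Why: Darzens condensation under chiral phase-transfer catalysis; the closest known reaction type is the cinchona-ammonium-catalysed Darzens reaction of α-chloro ketones with aldehydes, here extended to an acyclic α-methyl chloro enone. Solid LiOH deprotonates 18 at C5, its only acidic carbon because C3 is vinylic and C1 has no hydrogen, so both C5 epimers merge in one enolate that enters the ether phase as an ion pair with the cinchona-ammonium cation. The enolate adds to the aldehyde carbon of 21 to form C5–C6 (aldolate 22), and the alkoxide then displaces chloride at C5 with inversion in a 3-exo-tet closure, the only ring this step closes. C5 and C6 are both new stereocentres; their absolute configuration is decided in the addition by the chiral cation, which screens one enolate face, because C1 and C3' are too remote to interfere. The trans arrangement of acyl group and C7 is expected because the aldol addition is reversible and the aldolate that reaches the anti-periplanar O–C–C–Cl geometry with C7 turned away from the acyl group closes fastest. The step also needs chemoselectivity against conjugate addition and aldehyde self-condensation: the quaternary C1 screens C2, and 21 is used in excess. The product has no hydrogen at C5 and is therefore stable to the base, and since 18 is a single enantiomer any stereoisomeric oxirane is a diastereomer that chromatography removes.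

Step 16
Reactants: 23 trans-epoxy enone
Product: 24 (1S,2E,4S,7R)-1-{(2S,3S)-3-[4-(tert-butyldimethylsilyloxy)butyl]-2-methyloxiran-2-yl}-4-{2-[(tert-butyldimethylsilyl)oxy]ethyl}-4,8-dimethyl-7-[(triisopropylsilyl)oxy]nona-2,8-dien-1-ol (erythro; ring numbering 4S,5S,6S)
Conditions: Zn(BH4)2, Et2O, −20 °C
Reagents that add atoms: none
Why: Chelation-controlled 1,2-reduction; zinc bridges the carbonyl and oxirane oxygens and hydride attacks C4 from the face away from C6, giving the erythro (4S) alcohol. Zn(BH4)2 reduces enones at the carbonyl and leaves the oxirane and silyl ethers alone.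

Step 17
Reactants: 24 erythro (4S) alcohol; 25 3-methylbut-2-enoic acid
Product: 26 (4R)-3-methylbut-2-enoate of the C4 alcohol (ring numbering 1S,4R,5R,6S,3'R; threo; silyl ethers as in 24)
Conditions: 25, PPh3, diisopropyl azodicarboxylate, toluene, 0 °C → rt
Reagents that add atoms: none
Why: Mitsunobu esterification; the alkoxyphosphonium ion of 24 is displaced by the carboxylate with inversion, turning the erythro (4S) alcohol into the threo (4R) ester of the target. The allylic position helps substitution, while the quaternary C1 next to C2 disfavours the SN2' path.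

Step 18
Reactants: 26 bis-TBS senecioate
Product: 27 diol with free C10 and C12 hydroxyls (ring numbering 1S,4R,5R,6S,3'R; C3' still a TIPS ether)
Conditions: HF·pyridine, pyridine, THF, 0 °C
Reagents that add atoms: none
Why: Buffered fluoride desilylation; primary TBS ethers are cleaved much faster than the hindered secondary TIPS ether, and excess pyridine keeps the medium mild enough for the oxirane and the allylic ester.

Step 19
Reactants: 27 diol
Product: 28 C10,C12-dialdehyde (ring numbering 1S,4R,5R,6S,3'R)
Conditions: Dess–Martin periodinane, NaHCO3, CH2Cl2, 0 °C → rt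
Reagents that add atoms: none
Why: Dess–Martin oxidation of both primary alcohols under bicarbonate buffer; the near-neutral conditions spare the oxirane, ester and silyl ether, and neither aldehyde has a stereocentre at its α-carbon.

Step 20
Reactants: 28 dialdehyde
Product: 29 eleven-membered (9E)-enal with C12 as the formyl carbon on C9 (1S,4R,5R,6S,3'R; C8 and C11 cis)
Conditions: (PhCH2)2NH·CF3CO2H (cat.), toluene, 50 °C, slow addition (final concentration 1 mM)
Reagents that add atoms: none
Why: Intramolecular aldol condensation through an enamine; the ammonium salt forms the enamine preferentially at C9, because the other α-carbon (C11) is neopentyl, and this adds to the C10 aldehyde, after which water is lost to give the conjugated enal. The steps before dehydration are reversible, so the more stable (E)-enal results, with formyl cis to H-10 and C8 cis to C11 as in the target. Slow addition at high dilution favours ring closure over oligomerisation.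

Step 21
Reactants: 29 macrocyclic enal
Product: 30 C3' triisopropylsilyl ether of the target (primary allylic alcohol at C12)
Conditions: NaBH4, CeCl3·7H2O, MeOH, −20 °C
Reagents that add atoms: none
Why: Luche reduction; borohydride with CeCl3 reduces the enal carbonyl 1,2, and the senecioate and oxirane are inert to it at this temperature.

Step 22
Reactants: 30 C3' silyl ether
Product: 31 target CNP0309478.2
Conditions: Bu4NF, AcOH, THF, 0 °C → rt
Reagents that add atoms: none
Why: Fluoride cleavage of the secondary TIPS ether; acetic acid buffers the alkoxide so that neither acyl migration nor oxirane opening is triggered, and no stereocentre is touched.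

## Compound list

1 | geraniol, (2E)-3,7-dimethylocta-2,6-dien-1-ol | CC(C)=CCC/C(C)=C/CO | starting material
2 | (2R,3R)-2,3-epoxygeraniol | CC(C)=CCC[C@@]1(C)O[C@@H]1CO | intermediate
3 | ethynyltrimethylsilane | C#C[Si](C)(C)C | starting material
4 | (2S,3R)-3,7-dimethyl-3-[(trimethylsilyl)ethynyl]oct-6-ene-1,2-diol | CC(C)=CCC[C@](C)(C#C[Si](C)(C)C)[C@H](O)CO | intermediate
5 | (2R)-2,6-dimethyl-2-[(trimethylsilyl)ethynyl]hept-5-enal | CC(C)=CCC[C@](C)(C#C[Si](C)(C)C)C=O | intermediate
6 | [(3S)-3-ethenyl-3,7-dimethyloct-6-en-1-yn-1-yl]trimethylsilane | CC(C)=CCC[C@](C)(C#C[Si](C)(C)C)C=C | intermediate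
7 | 9-{(3R)-3,7-dimethyl-3-[(trimethylsilyl)ethynyl]oct-6-en-1-yl}-9-borabicyclo[3.3.1]nonane (not isolated) | CC(C)=CCC[C@](C)(C#C[Si](C)(C)C)CCB1C2CCCC1CCC2 | intermediate
8 | (3S)-3,7-dimethyl-3-[(trimethylsilyl)ethynyl]oct-6-en-1-ol | CC(C)=CCC[C@](C)(C#C[Si](C)(C)C)CCO | intermediate
9 | tert-butyl({(3S)-3,7-dimethyl-3-[(trimethylsilyl)ethynyl]oct-6-en-1-yl}oxy)dimethylsilane | CC(C)=CCC[C@](C)(C#C[Si](C)(C)C)CCO[Si](C)(C)C(C)(C)C | intermediate
10 | tert-butyl({(3S)-5-[(2R)-3,3-dimethyloxiran-2-yl]-3-methyl-3-[(trimethylsilyl)ethynyl]pentyl}oxy)dimethylsilane | CC1(C)O[C@@H]1CC[C@](C)(C#C[Si](C)(C)C)CCO[Si](C)(C)C(C)(C)C | intermediate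
11 | (3R,6S)-8-[(tert-butyldimethylsilyl)oxy]-2,6-dimethyl-6-[(trimethylsilyl)ethynyl]oct-1-en-3-ol | C=C(C)[C@H](O)CC[C@](C)(C#C[Si](C)(C)C)CCO[Si](C)(C)C(C)(C)C | intermediate
12 | tert-butyl({(3S,6R)-3,7-dimethyl-6-[(triisopropylsilyl)oxy]-3-[(trimethylsilyl)ethynyl]oct-7-en-1-yl}oxy)dimethylsilane | C=C(C)[C@H](O[Si](C(C)C)(C(C)C)C(C)C)CC[C@](C)(C#C[Si](C)(C)C)CCO[Si](C)(C)C(C)(C)C | intermediate
13 | tert-butyl({(3S,6R)-3-ethynyl-3,7-dimethyl-6-[(triisopropylsilyl)oxy]oct-7-en-1-yl}oxy)dimethylsilane | C=C(C)[C@H](O[Si](C(C)C)(C(C)C)C(C)C)CC[C@](C)(C#C)CCO[Si](C)(C)C(C)(C)C | intermediate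
14 | propanoyl chloride | CCC(=O)Cl | starting material
15 | chlorobis(cyclopentadienyl)[(1E,3S,6R)-3-{2-[(tert-butyldimethylsilyl)oxy]ethyl}-3,7-dimethyl-6-[(triisopropylsilyl)oxy]octa-1,7-dien-1-yl]zirconium (not isolated) | C=C(C)[C@H](O[Si](C(C)C)(C(C)C)C(C)C)CC[C@](C)(/C=C/[Zr](Cl)(C1C=CC=C1)C1C=CC=C1)CCO[Si](C)(C)C(C)(C)C | intermediate
16 | (4E,6S,9R)-6-{2-[(tert-butyldimethylsilyl)oxy]ethyl}-6,10-dimethyl-9-[(triisopropylsilyl)oxy]undeca-4,10-dien-3-one | CCC(=O)/C=C/[C@@](C)(CC[C@@H](O[Si](C(C)C)(C(C)C)C(C)C)C(C)=C)CCO[Si](C)(C)C(C)(C)C | intermediate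
17 | trimethylsilyl dienol ether of 16, 3-(trimethylsilyloxy)undeca-2,4,10-triene (enol ether geometry not defined; not isolated) | CC=C(O[Si](C)(C)C)/C=C/[C@@](C)(CC[C@@H](O[Si](C(C)C)(C(C)C)C(C)C)C(C)=C)CCO[Si](C)(C)C(C)(C)C | intermediate
18 | fragment 1, (4E,6S,9R)-6-{2-[(tert-butyldimethylsilyl)oxy]ethyl}-2-chloro-6,10-dimethyl-9-[(triisopropylsilyl)oxy]undeca-4,10-dien-3-one (both epimers at the chlorine-bearing carbon) | CC(Cl)C(=O)/C=C/[C@@](C)(CC[C@@H](O[Si](C(C)C)(C(C)C)C(C)C)C(C)=C)CCO[Si](C)(C)C(C)(C)C | intermediate
19 | pentane-1,5-diol | OCCCCCO | starting material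
20 | 5-[(tert-butyldimethylsilyl)oxy]pentan-1-ol | OCCCCCO[Si](C)(C)C(C)(C)C | intermediate
21 | fragment 2, 5-[(tert-butyldimethylsilyl)oxy]pentanal | O=CCCCCO[Si](C)(C)C(C)(C)C | intermediate
22 | chlorohydrin aldolate, alkoxide of the (5S,6S)-5-chloro-6-hydroxy ketone (ring numbering; not isolated) | CC(C)(C)[Si](C)(C)OCCCC[C@H]([O-])[C@](C)(Cl)C(=O)/C=C/[C@@](C)(CC[C@@H](O[Si](C(C)C)(C(C)C)C(C)C)C(C)=C)CCO[Si](C)(C)C(C)(C)C | intermediate
23 | trans-epoxy enone, (2E,4S,7R)-1-{(2R,3S)-3-[4-(tert-butyldimethylsilyloxy)butyl]-2-methyloxiran-2-yl}-4-{2-[(tert-butyldimethylsilyl)oxy]ethyl}-4,8-dimethyl-7-[(triisopropylsilyl)oxy]nona-2,8-dien-1-one | CC(C)(C)[Si](C)(C)OCCCC[C@@H]1O[C@@]1(C)C(=O)/C=C/[C@@](C)(CC[C@@H](O[Si](C(C)C)(C(C)C)C(C)C)C(C)=C)CCO[Si](C)(C)C(C)(C)C | intermediate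
24 | erythro epoxy alcohol, C4 carbinol of 23 with ring-numbering configuration 1S,4S,5S,6S,3'R | CC(C)(C)[Si](C)(C)OCCCC[C@@H]1O[C@@]1(C)[C@@H](O)/C=C/[C@@](C)(CC[C@@H](O[Si](C(C)C)(C(C)C)C(C)C)C(C)=C)CCO[Si](C)(C)C(C)(C)C | intermediate
25 | 3-methylbut-2-enoic acid (senecioic acid) | CC(C)=CC(=O)O | starting material
26 | threo (4R) 3-methylbut-2-enoate, ring numbering 1S,4R,5R,6S,3'R, C10 and C12 as TBS ethers, C3' as TIPS ether | CC(C)(C)[Si](C)(C)OCCCC[C@@H]1O[C@@]1(C)[C@H](OC(=O)C=C(C)C)/C=C/[C@@](C)(CC[C@@H](O[Si](C(C)C)(C(C)C)C(C)C)C(C)=C)CCO[Si](C)(C)C(C)(C)C | intermediate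
27 | C10,C12-diol of 26 (C3' TIPS ether kept) | OCCCC[C@@H]1O[C@@]1(C)[C@H](OC(=O)C=C(C)C)/C=C/[C@@](C)(CC[C@@H](O[Si](C(C)C)(C(C)C)C(C)C)C(C)=C)CCO | intermediate
28 | C10,C12-dialdehyde | O=CCCC[C@@H]1O[C@@]1(C)[C@H](OC(=O)C=C(C)C)/C=C/[C@@](C)(CC[C@@H](O[Si](C(C)C)(C(C)C)C(C)C)C(C)=C)CC=O | intermediate
29 | eleven-membered enal, (1S,2E,4R,5R,6S,9E)-9-formyl-1,5-dimethyl-1-{(3R)-4-methyl-3-[(triisopropylsilyl)oxy]pent-4-enyl}-5,6-epoxycycloundeca-2,9-dien-4-yl 3-methylbut-2-enoate (ring numbering) | C=C(C)[C@H](O[Si](C(C)C)(C(C)C)C(C)C)CC[C@]1(C)/C=C/[C@@H](OC(=O)C=C(C)C)[C@]2(C)O[C@H]2CC/C(C=O)=C\C1 | intermediate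
30 | C3' triisopropylsilyl ether of the target (9-hydroxymethyl) | C=C(C)[C@H](O[Si](C(C)C)(C(C)C)C(C)C)CC[C@]1(C)/C=C/[C@@H](OC(=O)C=C(C)C)[C@]2(C)O[C@H]2CC/C(CO)=C\C1 | intermediate
31 | CNP0309478.2, (1S,2E,4R,5R,6S,9E)-9-(hydroxymethyl)-1-[(3R)-3-hydroxy-4-methylpent-4-enyl]-1,5-dimethyl-5,6-epoxycycloundeca-2,9-dien-4-yl 3-methylbut-2-enoate (ring numbering) | C=C(C)[C@H](O)CC[C@]1(C)/C=C/[C@@H](OC(=O)C=C(C)C)[C@]2(C)O[C@H]2CC/C(CO)=C\C1 | target

## Step count and risks

Total: 22 steps. Longest linear sequence: 20 steps (steps 1–12 and 15–22); fragment 2 adds steps 13 and 14.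

**Step 15 (key step).** The likely failure is insufficient facial discrimination by the ion pair at a fully substituted enolate carbon, together with erosion of the trans preference, so that oxirane diastereomers form side by side; self-condensation of the aldehyde can also consume the partner. Fallback, setting out from **21** and **13** and returning at **23**: the oxirane is made by asymmetric epoxidation and the C3–C4 bond is formed afterwards.
- **21** is olefinated with Ph3P=C(CH3)CO2Et to ethyl (2E)-7-[(tert-butyldimethylsilyl)oxy]-2-methylhept-2-enoate F1.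
- i-Bu2AlH reduces this to (2E)-7-[(tert-butyldimethylsilyl)oxy]-2-methylhept-2-en-1-ol F2.
- Sharpless epoxidation with Ti(OiPr)4, L-(+)-diethyl tartrate and t-BuOOH gives [(2S,3S)-3-{4-[(tert-butyldimethylsilyl)oxy]butyl}-2-methyloxiran-2-yl]methanol F3.
- Dess–Martin oxidation gives (2R,3S)-3-{4-[(tert-butyldimethylsilyl)oxy]butyl}-2-methyloxirane-2-carbaldehyde F4.
- Alkyne **13** is hydrozirconated to **15**, transmetalated with Me2Zn and added to F4 to give the C4-epimeric epoxy allylic alcohols F5, which Dess–Martin periodinane oxidises to **23**.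

**Step 20.** Oligomerisation can outrun closure of the strained eleven-membered ring, the enamine can form on the wrong aldehyde, and prolonged heating with the amine salt can open the oxirane. Fallback, setting out from **18** and returning at **29**: the same bond is closed by an irreversible intramolecular Horner–Wadsworth–Emmons reaction, with the phosphonate introduced after the Darzens step.
- **18** is condensed as in step 15 with 3-[(triethylsilyl)oxy]propanal F6 to the C8-triethylsilyloxy epoxy enone F7.
- F7 is reduced with Zn(BH4)2 to the erythro alcohol F8 and esterified with **25** under Mitsunobu conditions to the (4R) senecioate F9.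
- Pyridinium p-toluenesulfonate in methanol removes only the triethylsilyl group to give the C8 alcohol F10; I2, PPh3 and imidazole give the C8 iodide F11.
- The sodium salt of diethyl [2-(methoxy(methyl)amino)-2-oxoethyl]phosphonate is alkylated by F11 to the C9 phosphonate amide F12.
- HF·pyridine frees the C10 alcohol F13, and Dess–Martin oxidation gives the C10 aldehyde F14.
- LiCl and DBU in acetonitrile at high dilution close the ring to the macrocyclic (E)-N-methoxy-N-methyl enamide F15.
- Cp2Zr(H)Cl reduces the amide to the aldehyde in the presence of the ester and gives **29**.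

**Step 17.** Substitution at a carbinol flanked by a fully substituted oxirane carbon may be slow with an acid as weak as **25**, letting elimination or allylic transposition compete. Fallback, setting out from **24** and returning at **26**: inversion and acylation are separated. Mitsunobu reaction with the stronger 4-nitrobenzoic acid gives the (4R) 4-nitrobenzoate F16; K2CO3 in methanol frees the threo (4R) alcohol F17; and this is acylated with **25** using dicyclohexylcarbodiimide and 4-(dimethylamino)pyridine to give **26**.

**Step 2.** The alane may attack C2, or the Lewis acid may induce a hydride or alkyl shift in the trisubstituted oxirane, in place of substitution at the fully substituted carbon. Fallback, setting out from **1** and returning at **6**: geraniol is converted with ClP(O)(OEt)2 and pyridine into geranyl diethyl phosphate F18. This undergoes copper-catalysed enantioselective SN2' substitution with (i-Bu)2Al–C≡C–SiMe3, made from **3** and i-Bu2AlH with catalytic Et3N, using CuCl2·2H2O and a chiral sulfonate-bearing N-heterocyclic carbene ligand, which gives **6** directly and makes steps 1–4 unnecessary.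

## Further compounds

F1 | step 15 | ethyl (2E)-7-[(tert-butyldimethylsilyl)oxy]-2-methylhept-2-enoate | CCOC(=O)/C(C)=C/CCCCO[Si](C)(C)C(C)(C)C
F2 | step 15 | (2E)-7-[(tert-butyldimethylsilyl)oxy]-2-methylhept-2-en-1-ol | OC/C(C)=C/CCCCO[Si](C)(C)C(C)(C)C
F3 | step 15 | [(2S,3S)-3-{4-[(tert-butyldimethylsilyl)oxy]butyl}-2-methyloxiran-2-yl]methanol | OC[C@]1(C)O[C@H]1CCCCO[Si](C)(C)C(C)(C)C
F4 | step 15 | (2R,3S)-3-{4-[(tert-butyldimethylsilyl)oxy]butyl}-2-methyloxirane-2-carbaldehyde | O=C[C@]1(C)O[C@H]1CCCCO[Si](C)(C)C(C)(C)C
F5 | step 15 | C4-epimeric epoxy allylic alcohols (24 and its 4R epimer) | CC(C)(C)[Si](C)(C)OCCCC[C@@H]1O[C@@]1(C)C(O)/C=C/[C@@](C)(CC[C@@H](O[Si](C(C)C)(C(C)C)C(C)C)C(C)=C)CCO[Si](C)(C)C(C)(C)C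
F6 | step 20 | 3-[(triethylsilyl)oxy]propanal | O=CCCO[Si](CC)(CC)CC
F7 | step 20 | C8-triethylsilyloxy epoxy enone (analogue of 23 ending at C8) | CC[Si](CC)(CC)OCC[C@@H]1O[C@@]1(C)C(=O)/C=C/[C@@](C)(CC[C@@H](O[Si](C(C)C)(C(C)C)C(C)C)C(C)=C)CCO[Si](C)(C)C(C)(C)C
F8 | step 20 | erythro (4S) alcohol of F7 | CC[Si](CC)(CC)OCC[C@@H]1O[C@@]1(C)[C@@H](O)/C=C/[C@@](C)(CC[C@@H](O[Si](C(C)C)(C(C)C)C(C)C)C(C)=C)CCO[Si](C)(C)C(C)(C)C
F9 | step 20 | (4R) 3-methylbut-2-enoate of F8 | CC[Si](CC)(CC)OCC[C@@H]1O[C@@]1(C)[C@H](OC(=O)C=C(C)C)/C=C/[C@@](C)(CC[C@@H](O[Si](C(C)C)(C(C)C)C(C)C)C(C)=C)CCO[Si](C)(C)C(C)(C)C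
F10 | step 20 | C8 primary alcohol | OCC[C@@H]1O[C@@]1(C)[C@H](OC(=O)C=C(C)C)/C=C/[C@@](C)(CC[C@@H](O[Si](C(C)C)(C(C)C)C(C)C)C(C)=C)CCO[Si](C)(C)C(C)(C)C
F11 | step 20 | C8 primary iodide | ICC[C@@H]1O[C@@]1(C)[C@H](OC(=O)C=C(C)C)/C=C/[C@@](C)(CC[C@@H](O[Si](C(C)C)(C(C)C)C(C)C)C(C)=C)CCO[Si](C)(C)C(C)(C)C
F12 | step 20 | C9 diethyl phosphonate N-methoxy-N-methylamide (both C9 epimers) | CCOP(=O)(OCC)C(CC[C@@H]1O[C@@]1(C)[C@H](OC(=O)C=C(C)C)/C=C/[C@@](C)(CC[C@@H](O[Si](C(C)C)(C(C)C)C(C)C)C(C)=C)CCO[Si](C)(C)C(C)(C)C)C(=O)N(C)OC
F13 | step 20 | C10 alcohol of F12 | CCOP(=O)(OCC)C(CC[C@@H]1O[C@@]1(C)[C@H](OC(=O)C=C(C)C)/C=C/[C@@](C)(CC[C@@H](O[Si](C(C)C)(C(C)C)C(C)C)C(C)=C)CCO)C(=O)N(C)OC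
F14 | step 20 | C10 aldehyde of F12 | CCOP(=O)(OCC)C(CC[C@@H]1O[C@@]1(C)[C@H](OC(=O)C=C(C)C)/C=C/[C@@](C)(CC[C@@H](O[Si](C(C)C)(C(C)C)C(C)C)C(C)=C)CC=O)C(=O)N(C)OC
F15 | step 20 | eleven-membered (9E)-N-methoxy-N-methyl enamide (C3' TIPS ether) | C=C(C)[C@H](O[Si](C(C)C)(C(C)C)C(C)C)CC[C@]1(C)/C=C/[C@@H](OC(=O)C=C(C)C)[C@]2(C)O[C@H]2CC/C(C(=O)N(C)OC)=C\C1
F16 | step 17 | (4R) 4-nitrobenzoate of the C4 alcohol | CC(C)(C)[Si](C)(C)OCCCC[C@@H]1O[C@@]1(C)[C@H](OC(=O)c1ccc(cc1)[N+](=O)[O-])/C=C/[C@@](C)(CC[C@@H](O[Si](C(C)C)(C(C)C)C(C)C)C(C)=C)CCO[Si](C)(C)C(C)(C)C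
F17 | step 17 | threo (4R) epoxy alcohol, C4 epimer of 24 | CC(C)(C)[Si](C)(C)OCCCC[C@@H]1O[C@@]1(C)[C@H](O)/C=C/[C@@](C)(CC[C@@H](O[Si](C(C)C)(C(C)C)C(C)C)C(C)=C)CCO[Si](C)(C)C(C)(C)C
F18 | step 2 | geranyl diethyl phosphate | CCOP(=O)(OCC)OC/C=C(\C)CCC=C(C)C
A1 | alternative 1 | cis-1,2-dialkenylcycloheptanol with C4 PMB ether and C5,C6 acetonide (drawn for a chair-like transition state) | C=C[C@@]1(O)CC[C@H]2OC(C)(C)O[C@@]2(C)[C@H](OCc3ccc(OC)cc3)[C@H]1/C=C(\C)CC[C@@H](O[Si](C)(C)C(C)(C)C)C(C)=C
A2 | alternative 1 | eleven-membered C9 enol triflate with C4 PMB ether and C5,C6 acetonide | C=C(C)[C@H](O[Si](C)(C)C(C)(C)C)CC[C@]1(C)/C=C/[C@@H](OCc2ccc(OC)cc2)[C@]3(C)OC(C)(C)O[C@@H]3CC/C(OS(=O)(=O)C(F)(F)F)=C\C1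
A3 | alternative 2 | acyclic C5 (E)-alkenyl iodide with C4 enal | C=C(C)[C@H](O[Si](C)(C)C(C)(C)C)CC[C@](C)(/C=C/C=O)C/C=C(CO[Si](C)(C)C(C)(C)C)\CC/C=C(\C)I
A4 | alternative 2 | eleven-membered trienol (both C4 epimers) | C=C(C)[C@H](O[Si](C)(C)C(C)(C)C)CC[C@]1(C)/C=C/C(O)/C(C)=C/CC/C(CO[Si](C)(C)C(C)(C)C)=C\C1
A5 | alternative 3 | acyclic C9 phosphonoacetate with C10 aldehyde and C4 triethylsilyl ether | C=C(C)[C@H](O[Si](C)(C)C(C)(C)C)CC[C@@](C)(CC=O)/C=C/[C@@H](O[Si](CC)(CC)CC)[C@]1(C)O[C@H]1CCC(C(=O)OCC)P(=O)(OCC)OCC
A6 | alternative 3 | eleven-membered C9 ethyl enoate | C=C(C)[C@H](O[Si](C)(C)C(C)(C)C)CC[C@]1(C)/C=C/[C@@H](O[Si](CC)(CC)CC)[C@]2(C)O[C@H]2CC/C(C(=O)OCC)=C\C1
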